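**Retrosynthetic overview**

1. Atom labels: seven-membered ring C1(side chain)–C5(Me)=C6–C7–C8(O)–C9–C10(Me); side chain C2(O-angeloyl)–C3–C4(O-acetyl); lactone C7–C11(=C13)–C12(=O)–O–C8.
2. The C4 acetate, the C2 angelate and the C11=C13 methylene are added last. The C5(Me)=C6 alkene comes from a C5 ketone through its kinetic C5–C6 enol triflate. The cis-fused lactone ring is closed by a bromoacetal radical cyclisation from the C8 oxygen onto C7 of the C5 enone.
3. The feature on which the route rests: the contiguous triad C10(Me)/C1/C2(O) is the β-carbon, the α-carbon and the aldol carbinol of that C5 ketone. A methylcuprate addition with aldol trapping on (R)-4-silyloxycyclohepta-2,6-dienone therefore forms C10–CH3 and C1–C2 in one operation, with C8 as the only stereocentre already present.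
4. The dienone comes from cyclohepta-1,3-diene (singlet oxygen, enantioselective Kornblum–DeLaMare opening, silylation, Saegusa oxidation); the aldehyde comes from propane-1,3-diol.
5. Ring order: the carbocycle is purchased; the lactone ring is the only ring formed (step 12), after the key step.

Key step: step 8

Remarks on the chemistry:
- Assumption: in step 2 the cinchona catalyst is taken from the pseudoenantiomeric series that gives the R alcohol; the sense of induction has to be confirmed on the first run.
- The C8 oxygen carries triethylsilyl, not tert-butyldimethylsilyl, so that it can be unmasked selectively once the C2 hydroxyl is capped as its TBS ether.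
- The acetal carbon in 19–23, the lactol carbon in 24 and C11 in 27 and 28 are epimer mixtures that converge later.

**Step 1**
Reactants: 1 cyclohepta-1,3-diene
Product: 2 6,7-dioxabicyclo[3.2.2]non-8-ene (meso endoperoxide)
Conditions: O2, hν (visible), tetraphenylporphyrin (cat.), CH2Cl2, 0 °C
Reagents that add atoms: dioxygen, O=O
Why: [4+2] photooxygenation of the s-cis diene by singlet oxygen should give the meso bicyclic endoperoxide, with no stereochemical choice to make.

**Step 2**
Reactants: 2 6,7-dioxabicyclo[3.2.2]non-8-ene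
Product: 3 (R)-4-hydroxycyclohept-2-en-1-one
Conditions: 9-O-acetylcupreidine or its pseudoenantiomer 9-O-acetylcupreine (5 mol%, whichever gives R), CH2Cl2, rt
Reagents that add atoms: none
Why: Enantioselective Kornblum–DeLaMare rearrangement, in which the chiral base removes one of the two enantiotopic bridgehead protons with O–O cleavage, so the ketone forms at that carbon and C8 is left as the R carbinol (desymmetrisation of a meso endoperoxide).

**Step 3**
Reactants: 3 (R)-4-hydroxycyclohept-2-en-1-one
Product: 4 (R)-4-(triethylsilyloxy)cyclohept-2-en-1-one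
Conditions: Et3SiCl, imidazole, CH2Cl2, 0 °C
Reagents that add atoms: chlorotriethylsilane, CC[Si](CC)(CC)Cl
Why: Standard silylation under mild imidazole conditions, which should not cause elimination of the γ-hydroxy enone; C8 is untouched.

**Step 4**
Reactants: 4 (R)-4-(triethylsilyloxy)cyclohept-2-en-1-one
Product: 6 (R)-triethyl{[4-(trimethylsilyloxy)cyclohepta-2,4-dien-1-yl]oxy}silane, via lithium dienolate 5 (not isolated)
Conditions: LiN(iPr)2 (LDA), THF, −78 °C; Me3SiCl, −78 to 0 °C; non-aqueous work-up, used crude
Reagents that add atoms: chlorotrimethylsilane, C[Si](C)(C)Cl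
Why: Kinetic deprotonation of an enone by LDA takes place at the α′ methylene (C1) and not at the γ carbon C8, and O-silylation of the cross-conjugated dienolate gives the 2-silyloxy diene (silyl enol ether formation).

**Step 5**
Reactants: 6 (R)-triethyl{[4-(trimethylsilyloxy)cyclohepta-2,4-dien-1-yl]oxy}silane
Product: 7 (R)-4-(triethylsilyloxy)cyclohepta-2,6-dien-1-one
Conditions: Pd(OAc)2 (1.05 equiv), MeCN, rt
Reagents that add atoms: none
Why: Saegusa–Ito oxidation, in which a palladium enolate at C1 undergoes β-hydride elimination from C10, should install the second enone without base, so the base-labile silyloxy dienone is not exposed to elimination.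

**Step 6**
Reactants: 8 propane-1,3-diol; 9 4-methoxybenzyl chloride
Product: 10 3-(4-methoxybenzyloxy)propan-1-ol
Conditions: NaH (1 equiv), 8 (3 equiv), THF/DMF, 0 °C; 9, Bu4NI (cat.), rt
Reagents that add atoms: none
Why: Williamson ether synthesis; the excess of diol should keep the alkylation at the mono-ether stage.

**Step 7**
Reactants: 10 3-(4-methoxybenzyloxy)propan-1-ol
Product: 11 3-(4-methoxybenzyloxy)propanal
Conditions: PhI(OAc)2, TEMPO (cat.), CH2Cl2, rt
Reagents that add atoms: none
Why: The oxoammonium (TEMPO) oxidation of a primary alcohol stops at the aldehyde and tolerates the PMB ether.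

**Step 8**
Reactants: 7 (R)-4-(triethylsilyloxy)cyclohepta-2,6-dien-1-one; 12 methyllithium; 11 3-(4-methoxybenzyloxy)propanal
Product: 16 (4R,6R,7R)-7-[(1S)-1-hydroxy-3-(4-methoxybenzyloxy)propyl]-6-methyl-4-(triethylsilyloxy)cyclohept-2-en-1-one, via lithium dimethylcuprate 13 (not isolated), via lithium enolate 14 (not isolated), via zirconocene enolate 15 (not isolated)
Conditions: 12 (2.2 equiv), CuI (1.1 equiv), Et2O, 0 °C; 7, −78 °C; Cp2ZrCl2 (1.2 equiv), THF, −78 to −40 °C; 11, −78 °C; aq NH4Cl at −78 °C
Reagents that add atoms: none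
Why: Me2CuLi complexes the C1=C10 enone, and oxidative addition to a β-cuprio enolate (formally trivalent copper) followed by reductive elimination forms C10–CH3 and leaves the C5 enolate regiospecifically toward C1; after transmetalation to zirconium this enolate adds to aldehyde 11 and forms C1–C2, which is the known tandem cuprate conjugate addition and enolate aldol trapping (three-component coupling) on cyclic enones. No ring closes in this step. C10 is expected to react in preference to C7 because C7 is flanked by C8 with its silyloxy group whereas C10 has only the C9 methylene beside it, and after the first addition the cross-conjugated dienolate is no longer an acceptor, so about one equivalent of cuprate cannot add a second time. At C10 the methyl should enter anti to the C8 silyloxy group, the 1,3-trans outcome familiar from 5-substituted cycloalkenones. At C1 the aldehyde should approach anti to the new C10 methyl (trans-2,3 relationship). At C2 the chlorozirconocene enolate is chosen because it gives syn aldols whatever the enolate geometry, whereas the closed transition state of the ring-locked E lithium or zinc enolate would favour anti; syn on this enolate face corresponds to the S carbinol.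

**Step 9**
Reactants: 16 the aldol adduct of step 8
Product: 17 (4R,6R,7R)-7-[(1S)-1-(tert-butyldimethylsilyloxy)-3-(4-methoxybenzyloxy)propyl]-6-methyl-4-(triethylsilyloxy)cyclohept-2-en-1-one
Conditions: tBuMe2SiOTf, 2,6-lutidine, CH2Cl2, −78 °C
Reagents that add atoms: tert-butyldimethylsilyl triflate, CC(C)(C)[Si](C)(C)OS(=O)(=O)C(F)(F)F
Why: Silyl triflate with a hindered pyridine base caps the hindered aldol hydroxyl at low temperature without retro-aldol or enol silylation, and it locks C2 before the C8 oxygen is unmasked.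

**Step 10**
Reactants: 17 the bis-silyl ether of step 9
Product: 18 (4R,6R,7R)-7-[(1S)-1-(tert-butyldimethylsilyloxy)-3-(4-methoxybenzyloxy)propyl]-4-hydroxy-6-methylcyclohept-2-en-1-one
Conditions: PPTS (cat.), MeOH/CH2Cl2, 0 °C
Reagents that add atoms: none
Why: Acid-catalysed methanolysis cleaves a secondary triethylsilyl ether much faster than a hindered secondary TBS ether, and the PMB ether and the β-silyloxy ketone are stable to it.

**Step 11**
Reactants: 18 the C8 alcohol of step 10
Product: 19 4-(2-bromo-1-ethoxyethoxy) derivative of 18 (bromoacetal on the C8 oxygen; acetal epimers)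
Conditions: ethyl vinyl ether, N-bromosuccinimide, CH2Cl2, −40 to 0 °C
Reagents that add atoms: ethyl vinyl ether, C=COCC; N-bromosuccinimide, O=C1CCC(=O)N1Br
Why: Haloacetalisation, in which the C8 hydroxyl captures the bromonium/oxocarbenium ion formed from the enol ether; it is the only free hydroxyl in the molecule.

**Step 12**
Reactants: 19 the bromoacetal of step 11
Product: 20 cis-fused bicyclic keto acetal (ring O8–CH(OEt)–C11H2–C7 fused at C7/C8; C5 ketone with C6H2; C10 methyl; C1 side chain with C2 OTBS and C4 OPMB)
Conditions: Bu3SnH (slow addition), AIBN (cat.), benzene, 80 °C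
Reagents that add atoms: none
Why: Ueno–Stork radical cyclisation, a 5-exo-trig addition of the nucleophilic alkyl radical to C7, the β-carbon of the enone; the two-atom tether from the C8 oxygen can only reach the same face, so the ring is cis-fused and C7 is set, and the α-keto radical at C6 is reduced by the tin hydride.

**Step 13**
Reactants: 20 the bicyclic keto acetal of step 12
Product: 22 C5–C6 enol triflate of 20, via lithium enolate 21 (not isolated)
Conditions: LiN(iPr)2 (LDA), THF, −78 °C; N-(5-chloropyridin-2-yl)triflimide (Comins' reagent), −78 °C; aq NH4Cl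
Reagents that add atoms: Comins' reagent, O=S(=O)(N(c1ccc(Cl)cn1)S(=O)(=O)C(F)(F)F)C(F)(F)F
Why: Kinetic deprotonation goes to the C6 methylene because C1 is a hindered methine between two stereocentres, and O-triflation at −78 °C fixes the double bond at C5=C6 without touching C1 or the β-silyloxy group (kinetic enol triflate formation).

**Step 14**
Reactants: 22 the enol triflate of step 13
Product: 23 C5-methyl C5=C6 alkene (bicyclic ethyl acetal; C2 OTBS; C4 OPMB)
Conditions: Me2Zn, Pd(PPh3)4 (5 mol%), THF, 0 °C to rt
Reagents that add atoms: dimethylzinc, C[Zn]C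
Why: Negishi coupling of an alkenyl triflate under zerovalent palladium catalysis replaces the triflate by methyl without moving the double bond, and the acetal and the ethers are inert to it.

**Step 15**
Reactants: 23 the methyl alkene acetal of step 14
Product: 24 lactol (hemiacetal at the former acetal carbon; epimers)
Conditions: AcOH/THF/H2O (3:1:1), 40 °C
Reagents that add atoms: water, O
Why: Mild aqueous acid hydrolysis of the 2-ethoxytetrahydrofuran acetal; the hindered TBS ether and the PMB ether should survive these conditions.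

**Step 16**
Reactants: 24 the lactol of step 15
Product: 25 cis-fused γ-lactone (C12 carbonyl, C11H2; C2 OTBS; C4 OPMB)
Conditions: PhI(OAc)2, TEMPO (cat.), CH2Cl2, rt
Reagents that add atoms: none
Why: Oxoammonium (TEMPO) oxidation of a lactol to the lactone; there is no other free hydroxyl, and the alkene and the PMB ether tolerate the reagent.

**Step 17**
Reactants: 25 the lactone of step 16
Product: 27 C11-(dimethylaminomethyl) lactone (Mannich base), via lactone lithium enolate 26 (not isolated)
Conditions: LiN(iPr)2 (LDA), THF, −78 °C; CH2=NMe2+ I− (Eschenmoser's salt), −78 °C to rt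
Reagents that add atoms: Eschenmoser's salt, C=[N+](C)C.[I-]
Why: Mannich reaction of the lactone enolate with the preformed iminium salt; C11 is the only enolisable position, and its configuration does not matter.

**Step 18**
Reactants: 27 the Mannich base of step 17
Product: 29 α-methylene lactone with C2 OTBS and C4 OPMB, via trimethylammonium iodide 28 (not isolated)
Conditions: MeI, MeOH, rt; then aq NaHCO3, CH2Cl2, rt
Reagents that add atoms: none
Why: Quaternisation followed by mild-base β-elimination of trimethylamine (Hofmann-type) gives the exocyclic C11=C13 alkene under conditions too weak to isomerise it into the ring.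

**Step 19**
Reactants: 29 the α-methylene lactone of step 18
Product: 30 C2 alcohol (α-methylene lactone; C4 OPMB)
Conditions: HF·pyridine, pyridine, THF, 0 °C to rt
Reagents that add atoms: none
Why: Buffered fluoride cleavage of the TBS ether, which leaves the PMB ether, the lactone and the exocyclic enoate untouched.

**Step 20**
Reactants: 30 the C2 alcohol of step 19; 31 angelic acid
Product: 33 C2 angelate (α-methylene lactone; C4 OPMB), via mixed anhydride 32 (not isolated)
Conditions: 31, 2,4,6-trichlorobenzoyl chloride, Et3N, toluene, rt; then 30, 80 °C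
Reagents that add atoms: none
Why: Yamaguchi esterification through the mixed anhydride without a nucleophilic catalyst, a protocol used for angelates because it avoids Z-to-E isomerisation to the tiglate; no other hydroxyl is free.

**Step 21**
Reactants: 33 the angelate of step 20
Product: 34 C4 primary alcohol (C2 angelate; α-methylene lactone)
Conditions: DDQ, CH2Cl2/pH 7 buffer, 0 °C to rt
Reagents that add atoms: none
Why: Oxidative cleavage of the PMB ether by DDQ through the benzylic oxocarbenium ion; the electron-poor enoates and the trisubstituted alkene are not oxidised under these conditions.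

**Step 22**
Reactants: 34 the C4 alcohol of step 21
Product: 35 CNP0163960.1 (C1 S, C2 S, C7 R, C8 R, C10 R)
Conditions: Ac2O, pyridine, CH2Cl2, 0 °C to rt
Reagents that add atoms: acetic anhydride, CC(=O)OC(C)=O
Why: Acetylation of the unhindered primary alcohol under conditions that leave the angelate geometry and the α-methylene lactone intact.

**Compound list**

1 | cyclohepta-1,3-diene | C1=CC=CCCC1 | starting material
2 | 6,7-dioxabicyclo[3.2.2]non-8-ene (meso) | C1C[C@H]2C=C[C@@H](C1)OO2 | intermediate
3 | (R)-4-hydroxycyclohept-2-en-1-one | O[C@@H]1CCCC(=O)C=C1 | intermediate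
4 | (R)-4-(triethylsilyloxy)cyclohept-2-en-1-one | CC[Si](CC)(CC)O[C@@H]1CCCC(=O)C=C1 | intermediate
5 | lithium (R)-5-(triethylsilyloxy)cyclohepta-1,6-dien-1-olate | CC[Si](CC)(CC)O[C@@H]1CCC=C([O-])C=C1.[Li+] | intermediate
6 | (R)-triethyl{[4-(trimethylsilyloxy)cyclohepta-2,4-dien-1-yl]oxy}silane | CC[Si](CC)(CC)O[C@@H]1CCC=C(O[Si](C)(C)C)C=C1 | intermediate
7 | (R)-4-(triethylsilyloxy)cyclohepta-2,6-dien-1-one | CC[Si](CC)(CC)O[C@@H]1CC=CC(=O)C=C1 | intermediate
8 | propane-1,3-diol | OCCCO | starting material
9 | 4-methoxybenzyl chloride | COc1ccc(CCl)cc1 | starting material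
10 | 3-(4-methoxybenzyloxy)propan-1-ol | OCCCOCc1ccc(OC)cc1 | intermediate
11 | 3-(4-methoxybenzyloxy)propanal | O=CCCOCc1ccc(OC)cc1 | intermediate
12 | methyllithium | [Li]C | starting material
13 | lithium dimethylcuprate | [Li+].C[Cu-]C | intermediate
14 | lithium (3R,5R)-3-methyl-5-(triethylsilyloxy)cyclohepta-1,6-dien-1-olate (C10 methyl trans to the C8 oxygen) | CC[Si](CC)(CC)O[C@@H]1C[C@@H](C)C=C([O-])C=C1.[Li+] | intermediate
15 | chlorobis(cyclopentadienyl)zirconium enolate corresponding to 14 (cyclopentadienyl rings drawn σ-bonded) | CC[Si](CC)(CC)O[C@@H]1C[C@@H](C)C=C(O[Zr](Cl)(C2C=CC=C2)C2C=CC=C2)C=C1 | intermediate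
16 | (4R,6R,7R)-7-[(1S)-1-hydroxy-3-(4-methoxybenzyloxy)propyl]-6-methyl-4-(triethylsilyloxy)cyclohept-2-en-1-one | CC[Si](CC)(CC)O[C@@H]1C[C@@H](C)[C@H]([C@H](CCOCc2ccc(OC)cc2)O)C(=O)C=C1 | intermediate
17 | (4R,6R,7R)-7-[(1S)-1-(tert-butyldimethylsilyloxy)-3-(4-methoxybenzyloxy)propyl]-6-methyl-4-(triethylsilyloxy)cyclohept-2-en-1-one | CC[Si](CC)(CC)O[C@@H]1C[C@@H](C)[C@H]([C@H](CCOCc2ccc(OC)cc2)O[Si](C)(C)C(C)(C)C)C(=O)C=C1 | intermediate
18 | (4R,6R,7R)-7-[(1S)-1-(tert-butyldimethylsilyloxy)-3-(4-methoxybenzyloxy)propyl]-4-hydroxy-6-methylcyclohept-2-en-1-one | O[C@@H]1C[C@@H](C)[C@H]([C@H](CCOCc2ccc(OC)cc2)O[Si](C)(C)C(C)(C)C)C(=O)C=C1 | intermediate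
19 | 4-(2-bromo-1-ethoxyethoxy) derivative of 18 (acetal epimers) | CCOC(CBr)O[C@@H]1C[C@@H](C)[C@H]([C@H](CCOCc2ccc(OC)cc2)O[Si](C)(C)C(C)(C)C)C(=O)C=C1 | intermediate
20 | cis-fused bicyclic keto acetal (C5 ketone; ethyl acetal; C2 OTBS; C4 OPMB) | CCOC1O[C@@H]2C[C@@H](C)[C@H]([C@H](CCOCc3ccc(OC)cc3)O[Si](C)(C)C(C)(C)C)C(=O)C[C@@H]2C1 | intermediate
21 | lithium C5–C6 enolate of 20 | CCOC1O[C@@H]2C[C@@H](C)[C@H]([C@H](CCOCc3ccc(OC)cc3)O[Si](C)(C)C(C)(C)C)C([O-])=C[C@@H]2C1.[Li+] | intermediate
22 | C5–C6 enol triflate of 20 | CCOC1O[C@@H]2C[C@@H](C)[C@H]([C@H](CCOCc3ccc(OC)cc3)O[Si](C)(C)C(C)(C)C)C(OS(=O)(=O)C(F)(F)F)=C[C@@H]2C1 | intermediate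
23 | C5-methyl C5=C6 alkene, bicyclic ethyl acetal | CCOC1O[C@@H]2C[C@@H](C)[C@H]([C@H](CCOCc3ccc(OC)cc3)O[Si](C)(C)C(C)(C)C)C(C)=C[C@@H]2C1 | intermediate
24 | lactol corresponding to 23 | OC1O[C@@H]2C[C@@H](C)[C@H]([C@H](CCOCc3ccc(OC)cc3)O[Si](C)(C)C(C)(C)C)C(C)=C[C@@H]2C1 | intermediate
25 | cis-fused γ-lactone (C2 OTBS; C4 OPMB) | O=C1O[C@@H]2C[C@@H](C)[C@H]([C@H](CCOCc3ccc(OC)cc3)O[Si](C)(C)C(C)(C)C)C(C)=C[C@@H]2C1 | intermediate
26 | lithium enolate of lactone 25 | [Li+].[O-]C=1O[C@@H]2C[C@@H](C)[C@H]([C@H](CCOCc3ccc(OC)cc3)O[Si](C)(C)C(C)(C)C)C(C)=C[C@@H]2C=1 | intermediate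
27 | C11-(dimethylaminomethyl) lactone (C11 epimers) | CN(C)CC1C(=O)O[C@@H]2C[C@@H](C)[C@H]([C@H](CCOCc3ccc(OC)cc3)O[Si](C)(C)C(C)(C)C)C(C)=C[C@H]12 | intermediate
28 | trimethylammonium iodide of 27 | C[N+](C)(C)CC1C(=O)O[C@@H]2C[C@@H](C)[C@H]([C@H](CCOCc3ccc(OC)cc3)O[Si](C)(C)C(C)(C)C)C(C)=C[C@H]12.[I-] | intermediate
29 | α-methylene lactone with C2 OTBS and C4 OPMB | C=C1C(=O)O[C@@H]2C[C@@H](C)[C@H]([C@H](CCOCc3ccc(OC)cc3)O[Si](C)(C)C(C)(C)C)C(C)=C[C@H]12 | intermediate
30 | α-methylene lactone with free C2 hydroxyl and C4 OPMB | C=C1C(=O)O[C@@H]2C[C@@H](C)[C@H]([C@H](CCOCc3ccc(OC)cc3)O)C(C)=C[C@H]12 | intermediate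
31 | angelic acid, (Z)-2-methylbut-2-enoic acid | C/C=C(/C)C(=O)O | starting material
32 | angelic 2,4,6-trichlorobenzoic anhydride | C/C=C(/C)C(=O)OC(=O)c1c(Cl)cc(Cl)cc1Cl | intermediate
33 | C2 angelate with C4 OPMB | C=C1C(=O)O[C@@H]2C[C@@H](C)[C@H]([C@H](CCOCc3ccc(OC)cc3)OC(=O)/C(C)=C\C)C(C)=C[C@H]12 | intermediate
34 | C2 angelate with free C4 hydroxyl | C=C1C(=O)O[C@@H]2C[C@@H](C)[C@H]([C@H](CCO)OC(=O)/C(C)=C\C)C(C)=C[C@H]12 | intermediate
35 | CNP0163960.1 | C=C1C(=O)O[C@@H]2C[C@@H](C)[C@H]([C@H](CCOC(C)=O)OC(=O)/C(C)=C\C)C(C)=C[C@H]12 | target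

**Step count**

Total: 22 steps. Longest linear sequence: 20 steps (steps 1–5 and 8–22); the aldehyde branch (steps 6 and 7) joins at step 8.

**Steps most likely to fail**

1. Step 8. What may go wrong: methyl delivery to C7 in competition with C10, γ-deprotonation at C9 with loss of silanolate toward tropone, and incomplete syn selectivity at C2. The fallback closes the lactone ring precursor before the coupling, so that only one enone is left and the cis-fused ring directs the cuprate to its convex face. It sets out from 3. Ethyl vinyl ether and N-bromosuccinimide should convert 3 into the bromoacetal of the hydroxy enone F1. LDA at −78 °C should give its lithium dienolate F2, which Me3SiCl traps as the trimethylsilyl dienol ether F3, and Pd(OAc)2 in MeCN should oxidise this to the bromoacetal dienone F4. Bu3SnH/AIBN should then cyclise the radical 5-exo onto C7 and give the cis-fused bicyclic enone F5, in which C1=C10 is the only acceptor. Addition of 13 should give the lithium enolate F6, Cp2ZrCl2 the zirconocene enolate F7, and aldehyde 11 the bicyclic aldol adduct F8. Silylation of F8 with tBuMe2SiOTf/2,6-lutidine returns to the route at 20.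

2. Step 5. What may go wrong: elimination of the silyloxy group toward tropone during or after the palladium oxidation, incomplete dehydrogenation, or desilylation by the acetic acid set free. The fallback replaces the palladium step by a selenoxide syn-elimination. It sets out from 6: PhSeCl in CH2Cl2 at −78 °C should give the α-phenylselanyl ketone F9. H2O2 with pyridine at 0 °C should oxidise it to the selenoxide F10, which eliminates on warming to rt and comes back to the route at 7.

3. Step 20. What may go wrong: slow acylation of the hindered C2 hydroxyl at 80 °C and Z-to-E isomerisation of the angeloyl unit to the tiglate. The fallback builds the Z enoate on the ester by olefination and never handles an activated angelic acid. It sets out from 30. Esterification with 2-[bis(2,2,2-trifluoroethoxy)phosphoryl]propanoic acid (DCC, cat. DMAP, CH2Cl2) should give the phosphonopropanoate ester F11. KN(SiMe3)2 with 18-crown-6 in THF at −78 °C should form its potassium phosphonate enolate F12, and acetaldehyde should then give the Z enoate by Still–Gennari olefination, coming back to the route at 33.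

**Further compounds**

F1 | step 8 | (R)-4-(2-bromo-1-ethoxyethoxy)cyclohept-2-en-1-one (acetal epimers) | CCOC(CBr)O[C@@H]1CCCC(=O)C=C1
F2 | step 8 | lithium dienolate of F1 | CCOC(CBr)O[C@@H]1CCC=C([O-])C=C1.[Li+]
F3 | step 8 | trimethylsilyl dienol ether of F1 | CCOC(CBr)O[C@@H]1CCC=C(O[Si](C)(C)C)C=C1
F4 | step 8 | (R)-4-(2-bromo-1-ethoxyethoxy)cyclohepta-2,6-dien-1-one | CCOC(CBr)O[C@@H]1CC=CC(=O)C=C1
F5 | step 8 | cis-fused bicyclic enone acetal (C5 ketone, C1=C10 alkene) | CCOC1O[C@@H]2CC=CC(=O)C[C@@H]2C1
F6 | step 8 | lithium enolate from methyl addition to F5 | CCOC1O[C@@H]2C[C@@H](C)C=C([O-])C[C@@H]2C1.[Li+]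
F7 | step 8 | chlorobis(cyclopentadienyl)zirconium enolate corresponding to F6 | CCOC1O[C@@H]2C[C@@H](C)C=C(O[Zr](Cl)(C3C=CC=C3)C3C=CC=C3)C[C@@H]2C1
F8 | step 8 | bicyclic aldol adduct (free C2 hydroxyl; C4 OPMB) | CCOC1O[C@@H]2C[C@@H](C)[C@H]([C@H](CCOCc3ccc(OC)cc3)O)C(=O)C[C@@H]2C1
F9 | step 5 | (4R)-7-(phenylselanyl)-4-(triethylsilyloxy)cyclohept-2-en-1-one (epimers at the selenium-bearing carbon) | CC[Si](CC)(CC)O[C@@H]1CCC([Se]c2ccccc2)C(=O)C=C1
F10 | step 5 | selenoxide of F9 | CC[Si](CC)(CC)O[C@@H]1CCC([Se](=O)c2ccccc2)C(=O)C=C1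
F11 | step 20 | C2 2-[bis(2,2,2-trifluoroethoxy)phosphoryl]propanoate of 30 | C=C1C(=O)O[C@@H]2C[C@@H](C)[C@H]([C@H](CCOCc3ccc(OC)cc3)OC(=O)C(C)P(=O)(OCC(F)(F)F)OCC(F)(F)F)C(C)=C[C@H]12
F12 | step 20 | potassium phosphonate enolate of F11 | C=C1C(=O)O[C@@H]2C[C@@H](C)[C@H]([C@H](CCOCc3ccc(OC)cc3)OC([O-])=C(C)P(=O)(OCC(F)(F)F)OCC(F)(F)F)C(C)=C[C@H]12.[K+]
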